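(The numbers in the tables were computed for substances that don't exist, noise included.)

- Late in the midnight run the flask had slowed: substrate went from 76.8% at 5.00 min to 74.7% at 12.0 min. So my decision was what to do at 15 min: wait, warm, draw off bis adduct, or charge more reagent.

| setting | midnight | summer | flask |
|---|---|---|---|
| substrate | 0.13 M | 0.13 M | 0.13 M |
| reagent | 0.80 equiv | 0.40 equiv | 0.800 equiv |
| temperature | −20 °C | −25 °C | −20 °C |
| remark | the very flask that is asked about, followed so far | run made earlier |  |
| time |  |  | 15 min |

| run | time / min | bis adduct / % | substrate / % |
|---|---|---|---|
| midnight | 1.00 | 4.6 | 86.1 |
| midnight | 2.00 | 8.6 | 80.7 |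
| midnight | 5.00 | 11.6 | 76.8 |
| midnight | 12.0 | 13.6 | 74.7 |
| summer | 0.833 | 1.4 | 94.4 |
| summer | 2.00 | 1.8 | 90.3 |
| summer | 4.00 | 4.9 | 87.4 |
| summer | 6.00 | 5.5 | 84.8 |

(each reading ± 0.5 percentage points)

- west: change nothing and wait 30 min more
- north: at 15 min add reagent, 50.0% of the amount charged, then wait 30 min
- north-east: at 15 min raise the temperature by 10 K, then wait 30 min
- south-west: at 15 min take out 90% of the bis adduct then present, then wait 30 min

- bis adduct taken out counts as made
- additions bring no volume worth counting

1. bis adduct, in percent of the substrate first charged, at 15 min
2. which option adds most bis adduct ("none" when 2 percentage points or less is all one gets) (west / north / north-east / south-west / none)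
3. bis adduct present, with what was taken out counted in, in percent of the substrate first charged, after north
4. bis adduct present, with what was taken out counted in, in percent of the substrate first charged, after south-west

- I took the gap in the balance at the last midnight reading, 11.7%, as single product, the stage between substrate and bis adduct.
- My zero was the symmetric case, both additions equally fast. At that reading it gives 3.51% bis adduct, and the flask read 13.6%, more than that zero.
- With s the fraction of substrate left, I used single product = (s − s^κ)/(κ − 1) and bis adduct = 1 − s − single product. Here κ is the selectivity factor, how many times faster single product takes reagent than substrate does at equal concentrations. Solving by repeated substitution gave a reading of 5.83, with the scatter of its readings.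
- As a check on another run, the last summer reading, substrate 84.8%, gives 5.56% by this curve, and the summer run read 5.5%.
- At the last midnight reading the curve's slope is 0.912: nearly all of each further point of substrate lost becomes bis adduct. Clearing the margin of 2 percentage points in this flask therefore takes about 2.2 points of substrate.
- The last midnight interval brought 2.1 points of substrate, and I expected the slowing pace to leave waiting short of that margin. Substrate lost plus bis adduct, the reagent taken up by the two additions, accounts for half of the reagent charge, yet the flask had slowed, so I planned to charge reagent.
- The forecast gave 14% at 15 min (13.2% to 14.8%), chose north, put that option at 26% (22.5% to 29.5%) and south-west at 14.3% (13.4% to 15.5%). Its ground for the stall was that “the remaining reagent has probably decomposed, with a lifetime of a minute or two”.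

    reagent + single product → bis adduct (k = 0.204 /M/s, Ea = 36.0 kJ/mol)
    substrate + reagent → single product (k = 0.0366 /M/s, Ea = 42.0 kJ/mol)
    2 reagent → self-condensation product (k = 0.0779 /M/s, Ea = 41.0 kJ/mol)
    (constants at −20 °C)

The flask held 13.4% bis adduct at 15 min, and north added 13 points, reaching 26.5%, while west added 0.026 points and south-west ended at 13.5%. Free reagent stood at 0.0690% of its charge at 15.0 min. With substrate at 74.5% in this flask, κ gives 13.8% bis adduct. The neighbour charged with 1.40 equiv ended with substrate at 67.5%, where κ gives 20.6%, and that neighbour held 20.2%.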